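## Retrosynthetic overview

1. The target comes from a cycloadduct that carries C1 as CHO and C5 as CH–OSiEt3, by one chromic acid oxidation (CHO → CO2H, CH–OSi → C=O).
2. The cycloadduct comes from an intramolecular Diels–Alder reaction of an all-E 14-phenyltetradeca-2,7,9,11,13-pentaenal (diene C7=C8–C9=C10, dienophile C2=C3). The cyclohexene ([4+2] ring) and the cyclopentane (C4–C5–C6 tether) close in the same step, so both rings form together and last.
3. The enal dienophile comes from a C3 aldehyde by Wittig olefination. The phenyl tetraene comes from a C7 aldehyde by four iterative E-selective olefinations (C7=C8, C9=C10, C11=C12, C13=C14).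
4. The C4–C5 bond comes from an anti-selective, Felkin-controlled boron aldol of benzyl butanoate with (S)-2-methyl-3-(triethylsilyloxy)propanal, made from methyl (S)-3-hydroxy-2-methylpropanoate. Its stereocentre (C6) sets C4 and C5, and these set C2, C3, C7 and C10 in the cycloaddition.

Numbering: C1–C14 are the chain carbons of the linear precursor (C1 = carboxyl carbon, C14 = CHPh).

Assumption: 2-(triphenylphosphoranylidene)butanal and dicyclohexylboron triflate are taken as purchasable reagents.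

## Route

Step 1
Reactants: 1 methyl (S)-3-hydroxy-2-methylpropanoate
Product: 2 methyl (S)-2-methyl-3-(triethylsilyloxy)propanoate
Conditions: TESCl, imidazole, CH2Cl2, 0 °C → rt
Reagents that add atoms: chlorotriethylsilane, CC[Si](Cl)(CC)CC
Why: Silyl ether formation at the primary hydroxyl; the triethylsilyl ether later serves as a latent aldehyde, and the purchased stereocentre is not touched.

Step 2
Reactants: 2 methyl (S)-2-methyl-3-(triethylsilyloxy)propanoate
Product: 3 (S)-2-methyl-3-(triethylsilyloxy)propanal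
Conditions: i-Bu2AlH (1.1 equiv), CH2Cl2, −78 °C; MeOH, aq. KNaC4H4O6; crude aldehyde used at once
Reagents that add atoms: none
Why: Partial ester reduction; the aluminium hemiacetal is stable at −78 °C and gives the aldehyde only on work-up, and immediate use avoids racemisation of the α-centre.

Step 3
Reactants: 3 (S)-2-methyl-3-(triethylsilyloxy)propanal; 4 benzyl butanoate
Product: 6 benzyl (2R,3R,4S)-2-ethyl-3-hydroxy-4-methyl-5-(triethylsilyloxy)pentanoate, via enol borinate 5 (not isolated)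
Conditions: 4, c-Hex2BOTf, Et3N, CH2Cl2, −78 °C, 2 h; then 3, −78 → 0 °C; pH 7 buffer, MeOH, 30% H2O2, 0 °C
Reagents that add atoms: none
Why: Boron aldol reaction: c-Hex2BOTf/Et3N gives the E(O)-enol borinate 5, whose Zimmerman–Traxler chair gives the 2,3-anti aldol, and Felkin–Anh attack on the α-methyl aldehyde (the mode favoured for E-enolates because it avoids a syn-pentane clash) gives 3,4-syn, so the purchased centre fixes C2 and C3 of 6 (C4 and C5 of the chain).

Step 4
Reactants: 6 benzyl (2R,3R,4S)-2-ethyl-3-hydroxy-4-methyl-5-(triethylsilyloxy)pentanoate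
Product: 7 benzyl (2R,3R,4S)-2-ethyl-4-methyl-3,5-bis(triethylsilyloxy)pentanoate
Conditions: TESOTf, 2,6-lutidine, CH2Cl2, −78 °C
Reagents that add atoms: triethylsilyl trifluoromethanesulfonate, CC[Si](CC)(CC)OS(=O)(=O)C(F)(F)F
Why: Silylation of the hindered secondary alcohol with the silyl triflate blocks C5–OH through the polyene construction and prevents retro-aldol or elimination.

Step 5
Reactants: 7 benzyl (2R,3R,4S)-2-ethyl-4-methyl-3,5-bis(triethylsilyloxy)pentanoate
Product: 8 benzyl (2R,3R,4R)-2-ethyl-4-methyl-5-oxo-3-(triethylsilyloxy)pentanoate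
Conditions: (COCl)2, DMSO, CH2Cl2, −78 → −30 °C; then Et3N, −78 → 0 °C
Reagents that add atoms: none
Why: Swern oxidation applied directly to the silyl ether: the activated DMSO cleaves and oxidises only the unhindered primary triethylsilyl ether, the hindered secondary one stays, and the α-stereocentre survives the cold amine treatment (descriptor changes by priority only).

Step 6
Reactants: 8 benzyl (2R,3R,4R)-2-ethyl-4-methyl-5-oxo-3-(triethylsilyloxy)pentanoate; 9 2-(triphenylphosphoranylidene)propanal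
Product: 10 benzyl (2R,3R,4S,5E)-2-ethyl-4,6-dimethyl-7-oxo-3-(triethylsilyloxy)hept-5-enoate
Conditions: 9 (1.5 equiv), toluene, 80 °C
Reagents that add atoms: none
Why: Wittig olefination with a stabilised formyl ylide gives the (E)-trisubstituted enal (C7=C8), and the ylide is too weakly basic to epimerise the aldehyde or react with the benzyl ester.

Step 7
Reactants: 10 benzyl (2R,3R,4S,5E)-2-ethyl-4,6-dimethyl-7-oxo-3-(triethylsilyloxy)hept-5-enoate; 9 2-(triphenylphosphoranylidene)propanal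
Product: 11 benzyl (2R,3R,4S,5E,7E)-2-ethyl-4,6,8-trimethyl-9-oxo-3-(triethylsilyloxy)nona-5,7-dienoate
Conditions: 9 (2 equiv), toluene, 110 °C, dark
Reagents that add atoms: none
Why: A second Wittig homologation of the enal gives the (E,E)-dienal (C9=C10); the more conjugated product is less electrophilic, which limits over-homologation.

Step 8
Reactants: 11 benzyl (2R,3R,4S,5E,7E)-2-ethyl-4,6,8-trimethyl-9-oxo-3-(triethylsilyloxy)nona-5,7-dienoate; 12 2-(triphenylphosphoranylidene)butanal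
Product: 13 benzyl (2R,3R,4S,5E,7E,9E)-2,10-diethyl-4,6,8-trimethyl-11-oxo-3-(triethylsilyloxy)undeca-5,7,9-trienoate
Conditions: 12 (2.5 equiv), toluene, 110 °C, dark
Reagents that add atoms: none
Why: Wittig olefination with the ethyl-substituted formyl ylide installs C11=C12 with its ethyl branch, E-selective as for all stabilised ylides.

Step 9
Reactants: 13 benzyl (2R,3R,4S,5E,7E,9E)-2,10-diethyl-4,6,8-trimethyl-11-oxo-3-(triethylsilyloxy)undeca-5,7,9-trienoate; 14 diethyl benzylphosphonate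
Product: 16 benzyl (2R,3R,4S,5E,7E,9E,11E)-2,10-diethyl-4,6,8-trimethyl-12-phenyl-3-(triethylsilyloxy)dodeca-5,7,9,11-tetraenoate, via sodium phosphonate 15 (not isolated)
Conditions: 14, NaN(SiMe3)2, THF, −78 °C; then 13, −78 → 0 °C, dark
Reagents that add atoms: none
Why: Horner–Wadsworth–Emmons olefination with the preformed benzylphosphonate anion gives the (E)-styryl terminus; without free excess base the hindered ester α-proton is left alone, and the ester is no dienophile, so the tetraene is stable.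

Step 10
Reactants: 16 benzyl (2R,3R,4S,5E,7E,9E,11E)-2,10-diethyl-4,6,8-trimethyl-12-phenyl-3-(triethylsilyloxy)dodeca-5,7,9,11-tetraenoate
Product: 17 (2R,3R,4S,5E,7E,9E,11E)-2,10-diethyl-4,6,8-trimethyl-12-phenyl-3-(triethylsilyloxy)dodeca-5,7,9,11-tetraenal
Conditions: i-Bu2AlH (1.2 equiv), CH2Cl2, −78 °C; MeOH at −78 °C, aq. KNaC4H4O6; crude aldehyde used at once
Reagents that add atoms: none
Why: Partial ester reduction (cold quench of the aluminium hemiacetal) unmasks the C3 aldehyde only now, after all other aldehyde olefinations are finished; the polyene and silyl ether are inert to the hydride.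

Step 11
Reactants: 17 (2R,3R,4S,5E,7E,9E,11E)-2,10-diethyl-4,6,8-trimethyl-12-phenyl-3-(triethylsilyloxy)dodeca-5,7,9,11-tetraenal; 12 2-(triphenylphosphoranylidene)butanal
Product: 19 (1S,2R,3S,3aR,4R,5R,7aR)-3,4-diethyl-5-[(1E,3E)-2-ethyl-4-phenylbuta-1,3-dien-1-yl]-1,5,7-trimethyl-2-(triethylsilyloxy)-2,3,3a,4,5,7a-hexahydro-1H-indene-4-carbaldehyde, via pentaenal 18 (not isolated)
Conditions: 12 (2 equiv), BHT (cat.), degassed toluene (0.01 M), 90 °C then 110 °C, dark
Reagents that add atoms: none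
Why: Wittig olefination gives the (2E)-enal 18, which undergoes the intramolecular Diels–Alder reaction in the same pot through the endo-CHO, trans-fused transition state in which C4–H and C6–H lie in the planes of the dienophile and diene (minimal allylic 1,3-strain against the C2-ethyl and C8-methyl groups) and the C4-ethyl and C6-methyl groups are pseudo-equatorial, so that C4 and C6 set C2, C3, C7 and C10 as in the target.

Step 12
Reactants: 19 (1S,2R,3S,3aR,4R,5R,7aR)-3,4-diethyl-5-[(1E,3E)-2-ethyl-4-phenylbuta-1,3-dien-1-yl]-1,5,7-trimethyl-2-(triethylsilyloxy)-2,3,3a,4,5,7a-hexahydro-1H-indene-4-carbaldehyde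
Product: 21 (1S,3S,3aR,4R,5R,7aR)-3,4-diethyl-5-[(1E,3E)-2-ethyl-4-phenylbuta-1,3-dien-1-yl]-1,5,7-trimethyl-2-oxo-2,3,3a,4,5,7a-hexahydro-1H-indene-4-carboxylic acid, via hydroxy aldehyde 20 (not isolated)
Conditions: CrO3, H2SO4, H2O, acetone, 0 °C; i-PrOH quench
Reagents that add atoms: water, O
Why: Jones oxidation: the aqueous acid cleaves the triethylsilyl ether to 20, chromic acid oxidises the secondary alcohol to the ketone and the aldehyde (through its hydrate) to the acid, the C5–O bond is trans to C2 so no lactol can intervene, and the pseudo-equatorial C4 and C6 centres beside the new ketone are the stable epimers.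

## Compound list

1 | methyl (S)-3-hydroxy-2-methylpropanoate | COC(=O)[C@@H](C)CO | starting material
2 | methyl (S)-2-methyl-3-(triethylsilyloxy)propanoate | COC(=O)[C@@H](C)CO[Si](CC)(CC)CC | intermediate
3 | (S)-2-methyl-3-(triethylsilyloxy)propanal | O=C[C@@H](C)CO[Si](CC)(CC)CC | intermediate
4 | benzyl butanoate | CCCC(=O)OCc1ccccc1 | starting material
5 | [(1Z)-1-(benzyloxy)but-1-en-1-yl] dicyclohexylborinate, the E(O)-enolate (ethyl trans to O–B) | CC/C=C(\OCc1ccccc1)OB(C1CCCCC1)C1CCCCC1 | intermediate (not isolated)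
6 | benzyl (2R,3R,4S)-2-ethyl-3-hydroxy-4-methyl-5-(triethylsilyloxy)pentanoate | O=C(OCc1ccccc1)[C@H](CC)[C@H](O)[C@@H](C)CO[Si](CC)(CC)CC | intermediate
7 | benzyl (2R,3R,4S)-2-ethyl-4-methyl-3,5-bis(triethylsilyloxy)pentanoate | O=C(OCc1ccccc1)[C@H](CC)[C@H](O[Si](CC)(CC)CC)[C@@H](C)CO[Si](CC)(CC)CC | intermediate
8 | benzyl (2R,3R,4R)-2-ethyl-4-methyl-5-oxo-3-(triethylsilyloxy)pentanoate | O=C(OCc1ccccc1)[C@H](CC)[C@H](O[Si](CC)(CC)CC)[C@@H](C)C=O | intermediate
9 | 2-(triphenylphosphoranylidene)propanal | CC(C=O)=P(c1ccccc1)(c1ccccc1)c1ccccc1 | starting material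
10 | benzyl (2R,3R,4S,5E)-2-ethyl-4,6-dimethyl-7-oxo-3-(triethylsilyloxy)hept-5-enoate | O=C(OCc1ccccc1)[C@H](CC)[C@H](O[Si](CC)(CC)CC)[C@@H](C)/C=C(\C)C=O | intermediate
11 | benzyl (2R,3R,4S,5E,7E)-2-ethyl-4,6,8-trimethyl-9-oxo-3-(triethylsilyloxy)nona-5,7-dienoate | O=C(OCc1ccccc1)[C@H](CC)[C@H](O[Si](CC)(CC)CC)[C@@H](C)/C=C(C)/C=C(\C)C=O | intermediate
12 | 2-(triphenylphosphoranylidene)butanal | CCC(C=O)=P(c1ccccc1)(c1ccccc1)c1ccccc1 | starting material
13 | benzyl (2R,3R,4S,5E,7E,9E)-2,10-diethyl-4,6,8-trimethyl-11-oxo-3-(triethylsilyloxy)undeca-5,7,9-trienoate | O=C(OCc1ccccc1)[C@H](CC)[C@H](O[Si](CC)(CC)CC)[C@@H](C)/C=C(C)/C=C(C)/C=C(\CC)C=O | intermediate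
14 | diethyl benzylphosphonate | CCOP(=O)(OCC)Cc1ccccc1 | starting material
15 | sodium salt of the diethyl benzylphosphonate carbanion | [Na+].CCOP(=O)(OCC)[CH-]c1ccccc1 | intermediate (not isolated)
16 | benzyl (2R,3R,4S,5E,7E,9E,11E)-2,10-diethyl-4,6,8-trimethyl-12-phenyl-3-(triethylsilyloxy)dodeca-5,7,9,11-tetraenoate | O=C(OCc1ccccc1)[C@H](CC)[C@H](O[Si](CC)(CC)CC)[C@@H](C)/C=C(C)/C=C(C)/C=C(CC)/C=C/c1ccccc1 | intermediate
17 | (2R,3R,4S,5E,7E,9E,11E)-2,10-diethyl-4,6,8-trimethyl-12-phenyl-3-(triethylsilyloxy)dodeca-5,7,9,11-tetraenal | O=C[C@H](CC)[C@H](O[Si](CC)(CC)CC)[C@@H](C)/C=C(C)/C=C(C)/C=C(CC)/C=C/c1ccccc1 | intermediate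
18 | (2E,4S,5R,6S,7E,9E,11E,13E)-2,4,12-triethyl-6,8,10-trimethyl-14-phenyl-5-(triethylsilyloxy)tetradeca-2,7,9,11,13-pentaenal | O=C/C(CC)=C/[C@H](CC)[C@H](O[Si](CC)(CC)CC)[C@@H](C)/C=C(C)/C=C(C)/C=C(CC)/C=C/c1ccccc1 | intermediate (not isolated)
19 | (1S,2R,3S,3aR,4R,5R,7aR)-3,4-diethyl-5-[(1E,3E)-2-ethyl-4-phenylbuta-1,3-dien-1-yl]-1,5,7-trimethyl-2-(triethylsilyloxy)-2,3,3a,4,5,7a-hexahydro-1H-indene-4-carbaldehyde | CCC(/C=C/c1ccccc1)=C\[C@@]1(C)C=C(C)[C@@H]2[C@H]([C@H](CC)[C@H](O[Si](CC)(CC)CC)[C@H]2C)[C@@]1(CC)C=O | intermediate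
20 | (1S,2R,3S,3aR,4R,5R,7aR)-3,4-diethyl-5-[(1E,3E)-2-ethyl-4-phenylbuta-1,3-dien-1-yl]-2-hydroxy-1,5,7-trimethyl-2,3,3a,4,5,7a-hexahydro-1H-indene-4-carbaldehyde | CCC(/C=C/c1ccccc1)=C\[C@@]1(C)C=C(C)[C@@H]2[C@H]([C@H](CC)[C@H](O)[C@H]2C)[C@@]1(CC)C=O | intermediate (not isolated)
21 | (1S,3S,3aR,4R,5R,7aR)-3,4-diethyl-5-[(1E,3E)-2-ethyl-4-phenylbuta-1,3-dien-1-yl]-1,5,7-trimethyl-2-oxo-2,3,3a,4,5,7a-hexahydro-1H-indene-4-carboxylic acid | CCC(/C=C/c1ccccc1)=C\[C@@]1(C)C=C(C)[C@@H]2[C@H]([C@H](CC)C(=O)[C@H]2C)[C@@]1(CC)C(=O)O | target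

## Step count and risks

Total step count: 12. Longest linear sequence: 12 steps (from 1).

**Step 3 (stereoselectivity of the boron aldol).** The E(O)-enolisation of the butanoate or the Felkin preference may be insufficient. The fallback makes the C4–C5 bond by allylboration and sets out from aldehyde 3. Treatment with (E)-pent-2-enylboronic acid pinacol ester (toluene, −78 °C → rt) goes through a closed chair transition state, which gives the anti relationship of ethyl and hydroxyl, and by Felkin attack, which gives the syn relationship of hydroxyl and methyl. The product is the same stereotriad as in 6, (2S,3S,4S)-4-ethyl-2-methyl-1-(triethylsilyloxy)hex-5-en-3-ol F1, purified from its minor diastereomer. TESOTf/2,6-lutidine gives (3S,4S,5S)-3-ethyl-5-methyl-4,6-bis(triethylsilyloxy)hex-1-ene F2. Ozonolysis (O3, CH2Cl2, −78 °C; PPh3) gives (2R,3R,4S)-2-ethyl-4-methyl-3,5-bis(triethylsilyloxy)pentanal F3. Buffered NaClO2 oxidation (NaH2PO4, 2-methylbut-2-ene, t-BuOH/H2O) gives (2R,3R,4S)-2-ethyl-4-methyl-3,5-bis(triethylsilyloxy)pentanoic acid F4. BnBr/Cs2CO3 in DMF then returns to the route at benzyl ester 7.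

**Step 11 (one-pot Wittig/Diels–Alder).** The hindered aldehyde may react slowly with the hindered formyl ylide, and the thermal cycloaddition has to join two fully substituted carbons. The fallback separates the two events and sets out from aldehyde 17. The more nucleophilic ester ylide ethyl 2-(triphenylphosphoranylidene)butanoate (toluene, 60 °C) gives ethyl (2E,4S,5R,6S,7E,9E,11E,13E)-2,4,12-triethyl-6,8,10-trimethyl-14-phenyl-5-(triethylsilyloxy)tetradeca-2,7,9,11,13-pentaenoate F5, a poor dienophile that can be purified. i-Bu2AlH (CH2Cl2, −78 °C) gives (2E,4S,5R,6S,7E,9E,11E,13E)-2,4,12-triethyl-6,8,10-trimethyl-14-phenyl-5-(triethylsilyloxy)tetradeca-2,7,9,11,13-pentaen-1-ol F6. MnO2 (CH2Cl2, rt) gives pentaenal 18, now isolated. The cycloaddition is then run under Lewis acid catalysis (Me2AlCl, CH2Cl2, −78 → −20 °C), which lowers the temperature and reinforces the endo mode, and returns to the route at cycloadduct 19.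

**Step 12 (one-pot chromic acid oxidation).** The styryl diene may not tolerate the acidic oxidant, or the neopentyl aldehyde may oxidise too slowly. The fallback uses three mild operations and sets out from cycloadduct 19. HF·pyridine (THF/pyridine, 0 °C → rt) gives hydroxy aldehyde 20, now isolated. Dess–Martin periodinane (NaHCO3, CH2Cl2) gives (1S,3S,3aR,4R,5R,7aR)-3,4-diethyl-5-[(1E,3E)-2-ethyl-4-phenylbuta-1,3-dien-1-yl]-1,5,7-trimethyl-2-oxo-2,3,3a,4,5,7a-hexahydro-1H-indene-4-carbaldehyde F7. Pinnick oxidation (NaClO2, NaH2PO4, 2-methylbut-2-ene, t-BuOH/H2O) then returns to the route at the target 21.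

## Further compounds

F1 | step 3 | (2S,3S,4S)-4-ethyl-2-methyl-1-(triethylsilyloxy)hex-5-en-3-ol | C=C[C@H](CC)[C@H](O)[C@@H](C)CO[Si](CC)(CC)CC
F2 | step 3 | (3S,4S,5S)-3-ethyl-5-methyl-4,6-bis(triethylsilyloxy)hex-1-ene | C=C[C@H](CC)[C@H](O[Si](CC)(CC)CC)[C@@H](C)CO[Si](CC)(CC)CC
F3 | step 3 | (2R,3R,4S)-2-ethyl-4-methyl-3,5-bis(triethylsilyloxy)pentanal | O=C[C@H](CC)[C@H](O[Si](CC)(CC)CC)[C@@H](C)CO[Si](CC)(CC)CC
F4 | step 3 | (2R,3R,4S)-2-ethyl-4-methyl-3,5-bis(triethylsilyloxy)pentanoic acid | O=C(O)[C@H](CC)[C@H](O[Si](CC)(CC)CC)[C@@H](C)CO[Si](CC)(CC)CC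
F5 | step 11 | ethyl (2E,4S,5R,6S,7E,9E,11E,13E)-2,4,12-triethyl-6,8,10-trimethyl-14-phenyl-5-(triethylsilyloxy)tetradeca-2,7,9,11,13-pentaenoate | CCOC(=O)/C(CC)=C/[C@H](CC)[C@H](O[Si](CC)(CC)CC)[C@@H](C)/C=C(C)/C=C(C)/C=C(CC)/C=C/c1ccccc1
F6 | step 11 | (2E,4S,5R,6S,7E,9E,11E,13E)-2,4,12-triethyl-6,8,10-trimethyl-14-phenyl-5-(triethylsilyloxy)tetradeca-2,7,9,11,13-pentaen-1-ol | OC/C(CC)=C/[C@H](CC)[C@H](O[Si](CC)(CC)CC)[C@@H](C)/C=C(C)/C=C(C)/C=C(CC)/C=C/c1ccccc1
F7 | step 12 | (1S,3S,3aR,4R,5R,7aR)-3,4-diethyl-5-[(1E,3E)-2-ethyl-4-phenylbuta-1,3-dien-1-yl]-1,5,7-trimethyl-2-oxo-2,3,3a,4,5,7a-hexahydro-1H-indene-4-carbaldehyde | CCC(/C=C/c1ccccc1)=C\[C@@]1(C)C=C(C)[C@@H]2[C@H]([C@H](CC)C(=O)[C@H]2C)[C@@]1(CC)C=O
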